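## Structural features

Abietane numbering is used throughout: ring A is C1–C5 and C10, ring B is C5–C10, ring C is C8, C9 and C11–C14; C18 and C19 sit on C4, C20 on C10.

- Ring C is a fully substituted p-quinone (carbonyls at C11 and C14) with an isopropyl group at C13 and an enol acetate at C12.
- Ring B carries a C6=C7 double bond that is conjugated through C8=C9 to the C11 carbonyl.
- Ring A is bridged by a δ-lactone from the C4 carboxyl carbon C19 to the oxygen on C20, so ring A and the lactone form a 2-oxabicyclo[3.3.1]nonan-3-one.
- The three stereocentres C4, C5 and C10 are contiguous. C4 and C10 are quaternary and flank C5; the lactone forces C19 and C20 onto one face, H5 lies on the other (trans A/B junction), and the target is (4S,5R,10R).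
- Fragile groups are the enol acetate (a vinylogous anhydride), the quinone with its extended dienone, the allylic and vinylogously acidic C5–H, and the lactone towards strong nucleophiles.
- The real difficulty is the quaternary C10 next to the hexasubstituted ring C, which must be set in absolute terms, and the relay of its configuration to C4 and C5.
- The key step exploits the fact that C8 and C9 of ring C carry ring B through C7 and C10. This is the pattern left when the unsubstituted C=C of an isopropyl-p-quinone adds across a 1-vinylcyclohexene whose ring is ring A, so ring B is the cycloadduct ring and C10 is the substituted diene terminus.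

## Logic of the disconnections

**26 ⇒ 25.** The acyl–O bond at C12 is cut. The enol acetate is the most labile group and is best made last. The forward step needs only O-acylation of an acidic hydroxyquinone.

**25 ⇒ 24 ⇒ 23.** The C12–O bond is cut. C12 is the only C–H of ring C and is the β-position of the C14 enone, so oxygen can be added there by nucleophilic oxidation at the end. Carrying this oxygen on the dienophile would make the other carbonyl the more basic one and reverse the regiochemistry of the cycloaddition. The forward steps need site-selective epoxidation of C12=C13 and a redox-neutral opening of the oxirane.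

**23 ⇒ 22.** The two quinone carbonyls are traced back to aryl methyl ethers. Ring C then travels as a robust arene through base, hydride and radical steps. The forward step must oxidise the arene without touching the conjugated C6=C7 bond.

**22 ⇒ 21 ⇒ 20.** The C18–H bond is traced to C18–I and then C18–O. C18 must come from a group identical to C19 so that C4 is not a stereocentre before the cycloaddition. The forward steps must remove a neopentyl oxygen; the radical step is placed after the alkene has left the β,γ-position to C18, which avoids a homoallyl radical rearrangement.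

**20 ⇒ 19.** The C5–H bond is cut and the double bond returned from C6=C7 to C5=C6, where the cycloaddition leaves it. C5 is therefore set by prototropy. The forward step needs thermodynamic control, and the lactone is installed first so that ring A is locked and the trans junction is the favoured one.

**19 ⇒ 18.** The C18 alcohol is traced to a carboxylic acid. The forward step must reduce a free acid beside a lactone and a hindered alkene.

**18 ⇒ 16.** The lactone C19–O bond, two ester O–alkyl bonds and the O–Si bond are cut. A C4 gem-diester and a C20 alcohol remain; only the ester cis to C20 can close, so C4 becomes stereogenic without a reagent-controlled step. tert-Butyl esters are chosen so that one acid treatment frees the alcohol and both acids and leaves the unlactonised carboxyl ready for reduction.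

**16 ⇒ 14.** Ring C is returned to the cis-fused enedione by cutting two O–methyl bonds and reversing the tautomerisation. The C8 and C9 stereocentres are spent here. The forward step needs O- rather than C-methylation and exclusion of air.

**14 ⇒ 11 + 13.** The C7–C8 and C9–C10 bonds are cut. This removes ring B and the only stereocentre that must be set by a reagent, and gives an achiral diene and a simple quinone. The forward step needs site, regio, endo and facial selectivity at a fully substituted diene terminus.

**13 ⇒ 12.** The C–O bond para to the phenol oxygen is cut. The forward step is a para-selective phenol oxidation.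

**11 ⇒ 10 ⇒ 9.** The O–Si bond is cut and C20 is raised to the ester level. C20 enters as the ester that makes the ring closure to 6 viable. The forward steps must reduce one conjugated methyl ester beside two tert-butyl esters and mask the alcohol from the Lewis acid.

**9 ⇒ 7 + 8.** The C5–C6 bond is cut. A C5 ketone serves as the handle for the vinyl group. The forward step is a cross-coupling at a tetrasubstituted enol triflate.

**7 ⇒ 6.** The C5–O sulfonate bond is cut. Only C10 can enolise, so one regioisomer is possible.

**6 ⇒ 5.** The C4–C5 bond is cut (Dieckmann).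
- A precursor with a single ester at the far end would not do. Closure of a malonate carbon onto a lone ester gives a ketone with no acidic hydrogen between two carbonyl groups, the equilibrium is not pulled over, and closure through the other α-carbon to a 1,3-diester takes over.
- With a malonate at both ends, the product keeps an acidic hydrogen at C10.
- The tert-butyl/methyl difference decides which malonate is the nucleophile.

**5 ⇒ 3 + 4 and 3 ⇒ 1 + 2.** The C1–C10 and C3–C4 bonds are cut. Two malonate alkylations on a three-carbon dielectrophile give the chain. The forward steps must avoid cyclobutane closure of 3.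

## Other disconnections considered

**Alternative 1:** Rings B and C are cut together at C8–C9, C11–C12 and C13–C14. In the forward sense the lactone-bearing diyne A2 and 3-methylbut-1-yne A3 are trimerised with Cp*RuCl(cod) (divalent ruthenium) to the arylboronate A1. The mechanism is oxidative cyclisation to a ruthenacyclopentadiene, insertion of A3 and reductive elimination.
- In its favour: three C–C bonds and two rings form in one step, against two bonds and one ring in the chosen plan. The lactone, C4, C5, C10 and the C6=C7 bond are all in place beforehand, so no alkene isomerisation and no late adjustment at C18 are needed. On these points Alternative 1 is the better plan.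
- The required orientation of A3 (isopropyl meta to boron) is the sterically normal one, so regiochemistry is equal to the chosen plan in reliability.
- Against it: A1 carries only a latent oxygen at C11, while C12 and C14 are C–H. Three C–O bonds remain to be made; the chosen dienophile delivers two of them.
- The stereochemical problem is moved into A2, a bicyclic lactone with an alkynyl group on quaternary C10 and a Z-enyne on C5. The key step does nothing to solve it, and A2 is likely to cost more steps than the cyclotrimerisation saves.

**Alternative 2:** The C10–C20 bond is cut. In the forward sense Rh2(OAc)4 (divalent rhodium) decomposes the diazoketone A5, and the carbenoid inserts into the tertiary, benzylic C10–H to give the bridged cyclopentanone A4.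
- In its favour: insertion proceeds with retention and the tether guarantees the cis relation of C19 and C20. This is equal to the certainty that lactonisation gives in the chosen plan. The trimethoxy ring C already holds the C12 oxygen, which is better than a late hydroxylation.
- Against it: the step makes one C–C bond, and A5 must already contain C4, C5 and C10 in a 20-nor trans-fused skeleton, with C10–H cis to the acyl group. Absolute control is again left to earlier chemistry.
- Insertion into the C2–H or C6–H bonds, ylide formation at the C11 methoxy group and arene cyclopropanation can compete.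
- The later C19–C20 cleavage is awkward. A Baeyer–Villiger oxidation would migrate quaternary C4 and put the ring oxygen on C4 instead of C20. A longer detour through C20 oxygenation, cleavage and reduction is needed, followed by dehydrogenation to C6=C7. Step economy after the key step is therefore worse than in the chosen plan.

**Alternative 3:** The C5–C10 and C3–C4 bonds are cut. In the forward sense the triene A7 undergoes a Lewis acid promoted intramolecular Diels–Alder reaction to the trans-fused tricycle A6.
- In its favour: rings A and B and all three stereocentres arise in one step from an achiral, linear precursor. C18 is already a methyl group and C19 the ester that lactonises, so the acid-to-methyl sequence of the chosen plan is not needed. The arene holds the C12 oxygen. On bond count and on the C4 substituents Alternative 3 is the better plan.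
- Against it: a trisubstituted dienophile must meet a diene terminus that bears an inside substituent, and two quaternary carbons form at once. The s-cis diene is strained and aryl conjugation is lost in the transition state.
- The trans junction requires one of two tether geometries.
- Enantiocontrol would rest on a chiral Lewis acid bound to a simple ester, which is less secure than activation of a quinone. The chosen plan has the better-founded absolute control.
- After the key step, the C1=C2 bond must be reduced and the C6=C7 bond introduced, so the step count is about equal.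

Key step: step 9

Assumption: the absolute sense of step 9 is taken from the pretransition-state model of the oxazaborolidinium–quinone complex (boron on the C11 oxygen syn to C9–H, the reacting edge stacked on a phenyl ring). On this model the (S)-catalyst delivers 14; the (R)-catalyst is equally available should the sense prove opposite.

## Route

Step 1
Reactants: 1 di-tert-butyl malonate; 2 1-bromo-3-chloropropane
Product: 3 di-tert-butyl 2-(3-chloropropyl)malonate
Conditions: NaH (1.0 equiv), THF/DMF, 0 °C; 2 (3 equiv), 0 °C → rt
Reagents that add atoms: none
Why: Malonic ester alkylation (SN2) at the bromide end, the better leaving group; one equivalent of base and excess 2 should hold back dialkylation and four-ring closure.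

Step 2
Reactants: 3 di-tert-butyl 2-(3-chloropropyl)malonate; 4 dimethyl malonate
Product: 5 1,1-di-tert-butyl 5,5-dimethyl pentane-1,1,5,5-tetracarboxylate
Conditions: 4 (2.5 equiv), NaH (2.2 equiv), NaI (cat.), DMF, 60 °C
Reagents that add atoms: none
Why: Malonic ester alkylation with in situ Finkelstein exchange; the excess and more acidic anion of 4 keeps 3 protonated, so cyclobutane formation from 3 should not compete.

Step 3
Reactants: 5 1,1-di-tert-butyl 5,5-dimethyl pentane-1,1,5,5-tetracarboxylate
Product: 6 1,1-di-tert-butyl 3-methyl 2-oxocyclohexane-1,1,3-tricarboxylate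
Conditions: NaH (1.2 equiv), MeOH (cat.), toluene, 80 °C; AcOH
Reagents that add atoms: none
Why: Dieckmann condensation (6-exo-trig): the di-tert-butyl malonate carbon C4 acylates on a methyl ester, tert-butyl esters being poor acceptors, and forms C4–C5. The product keeps an acidic β-keto ester hydrogen at C10, whose removal pulls the equilibrium over.

Step 4
Reactants: 6 1,1-di-tert-butyl 3-methyl 2-oxocyclohexane-1,1,3-tricarboxylate
Product: 7 1,1-di-tert-butyl 3-methyl 2-(trifluoromethanesulfonyloxy)cyclohex-2-ene-1,1,3-tricarboxylate
Conditions: NaH, Et2O, 0 °C; Tf2O, −78 → 0 °C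
Reagents that add atoms: triflic anhydride O=S(=O)(OS(=O)(=O)C(F)(F)F)C(F)(F)F
Why: O-sulfonylation of a β-keto ester enolate (enol triflate formation); C4 is quaternary, so only the C5=C10 enol triflate can form.

Step 5
Reactants: 7 1,1-di-tert-butyl 3-methyl 2-(trifluoromethanesulfonyloxy)cyclohex-2-ene-1,1,3-tricarboxylate; 8 tributyl(vinyl)stannane
Product: 9 1,1-di-tert-butyl 3-methyl 2-vinylcyclohex-2-ene-1,1,3-tricarboxylate
Conditions: Pd(PPh3)4 (5 mol %), LiCl, THF, 65 °C
Reagents that add atoms: none
Why: Stille cross-coupling forming C5–C6; β-triflyloxy enoates add readily to zerovalent palladium and the small vinyl group should tolerate the neighbouring quaternary C4.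

Step 6
Reactants: 9 1,1-di-tert-butyl 3-methyl 2-vinylcyclohex-2-ene-1,1,3-tricarboxylate
Product: 10 di-tert-butyl 3-(hydroxymethyl)-2-vinylcyclohex-2-ene-1,1-dicarboxylate
Conditions: i-Bu2AlH (2.3 equiv), CH2Cl2, −78 °C; aq. potassium sodium tartrate
Reagents that add atoms: none
Why: 1,2-Reduction of the conjugated methyl ester to the allylic alcohol; tert-butyl esters on a quaternary carbon accept hydride far more slowly at −78 °C. The alcohol cannot lactonise because that would put the C5=C10 bond at a bridgehead.

Step 7
Reactants: 10 di-tert-butyl 3-(hydroxymethyl)-2-vinylcyclohex-2-ene-1,1-dicarboxylate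
Product: 11 di-tert-butyl 3-[(tert-butyldimethylsilyloxy)methyl]-2-vinylcyclohex-2-ene-1,1-dicarboxylate
Conditions: TBSCl, imidazole, DMF, rt
Reagents that add atoms: tert-butyldimethylsilyl chloride CC(C)(C)[Si](C)(C)Cl
Why: Silylation of a primary allylic alcohol; the ether masks the hydroxyl from the Lewis acid of step 9.

Step 8
Reactants: 12 2-isopropylphenol
Product: 13 2-isopropyl-1,4-benzoquinone
Conditions: O2 (1 atm), Co(salen) (5 mol %), DMF, rt
Reagents that add atoms: dioxygen O=O
Why: Cobalt–salen catalysed para-oxygenation of a phenol to the p-quinone; the ortho isopropyl group and DMF should disfavour oxidative C–C coupling.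

Step 9
Reactants: 11 di-tert-butyl 3-[(tert-butyldimethylsilyloxy)methyl]-2-vinylcyclohex-2-ene-1,1-dicarboxylate; 13 2-isopropyl-1,4-benzoquinone
Product: 14 endo cycloadduct (8R,9R,10S): cis-fused enedione with C5=C6 and C12=C13 double bonds; two tert-butyl esters on C4; CH2OTBS on C10; H8, H9 and C20 on one face
Conditions: (S)-o-tolyl-oxazaborolidinium triflimide (20 mol %; from (S)-α,α-diphenylprolinol, tri-o-tolylboroxine and Tf2NH), CH2Cl2, −78 → −20 °C
Reagents that add atoms: none
Why: Concerted but asynchronous endo [4+2] cycloaddition, a Lewis acid catalysed quinone Diels–Alder reaction; the closest known types are Lewis acid promoted additions of quinones to 2,6,6-trisubstituted 1-vinylcyclohexenes and oxazaborolidinium-catalysed quinone cycloadditions. Boron binds the C11 carbonyl, the less hindered and more basic one (the isopropyl-bearing C13 is its β-carbon), on the lone pair syn to C9–H, so only the unsubstituted C8=C9 bond is activated and C8 becomes the electrophilic end. The unsubstituted diene terminus C7, which has the largest HOMO coefficient, bonds to C8 first and the fully substituted C10 then closes onto C9; this fixes the regiochemistry. Ring B is closed as the six-membered ring of the cycloaddition, suprafacially on both partners. Endo approach, with the quinone ring under C5–C6, puts H8, H9 and C20 on one face. Diene 11 has no stereocentre, so the quinone face left open by the catalyst (the other is covered by a phenyl ring of the diphenylcarbinol unit) alone sets C10 and with it C8 and C9. The step needs site selectivity, C7-to-C8 regiochemistry, endo selectivity and one face: the first two follow from quinone substitution and catalyst binding, the last two from secondary overlap and the catalyst pocket. The C4 diester disfavours the s-trans diene conformer, and the silyl ether and tert-butyl esters should survive at low temperature.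

Step 10
Reactants: 14 endo cycloadduct
Product: 16 (10R)-11,14-dimethoxy arene with C5=C6; two tert-butyl esters on C4; CH2OTBS on C10, via hydroquinone 15 (not isolated)
Conditions: K2CO3, acetone, rt (Ar); Me2SO4, reflux
Reagents that add atoms: dimethyl sulfate COS(=O)(=O)OC
Why: Base-mediated double enolisation of the cis-fused enedione gives the aromatic hydroquinone (tautomerisation), which is O-methylated in the same flask (Williamson ether synthesis). The C8 and C9 stereocentres are spent and quaternary C10 cannot epimerise.

Step 11
Reactants: 16 (10R)-11,14-dimethoxy arene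
Product: 18 (4S,10R)-lactone acid: 19,20-δ-lactone; free carboxyl as C18; C5=C6; 11,14-dimethoxy, via hydroxy diacid 17 (not isolated)
Conditions: TFA/CH2Cl2/H2O (10:10:1), anisole, 0 °C → rt; toluene, 60 °C
Reagents that add atoms: none
Why: Acidolysis of both tert-butyl esters and the primary silyl ether, then acid-catalysed (Fischer-type) lactonisation. Only the carboxyl on the same face of ring A as C20 can reach the alcohol, so C4 becomes stereogenic with C19 cis to C20.

Step 12
Reactants: 18 (4S,10R)-lactone acid
Product: 19 (4S,10R)-lactone alcohol: C18 as CH2OH; C5=C6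
Conditions: BH3·SMe2 (2.5 equiv), THF, 0 °C → rt; MeOH
Reagents that add atoms: none
Why: Chemoselective borane reduction of a free carboxylic acid through its acyloxyborane; this should be much faster than attack on the hindered lactone or on the trisubstituted alkene flanked by two quaternary carbons.

Step 13
Reactants: 19 (4S,10R)-lactone alcohol
Product: 20 (4S,5R,10R)-lactone alcohol with C6=C7 and H5 trans to C20
Conditions: KOt-Bu (2.5 equiv), DMSO, rt; AcOH
Reagents that add atoms: none
Why: Base-mediated prototropic alkene isomerisation of the 1,4- to 1,2-dihydronaphthalene type: deprotonation at the benzylic, allylic C7 and reprotonation at C5 bring the double bond into conjugation with ring C. Under these reversible conditions the C5 epimer with C6 equatorial on the lactone-locked ring A (trans junction) should predominate.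

Step 14
Reactants: 20 (4S,5R,10R)-lactone alcohol
Product: 21 (4R,5R,10R)-lactone iodide: C18 as CH2I
Conditions: I2, PPh3, imidazole, toluene, 90 °C
Reagents that add atoms: iodine II
Why: Appel-type iodination through the alkoxyphosphonium salt; the neopentyl carbon needs heat but has no β-hydrogen to eliminate.

Step 15
Reactants: 21 (4R,5R,10R)-lactone iodide
Product: 22 (4S,5R,10R)-11,14-dimethoxyabieta-6,8,11,13-tetraen-19,20-olide
Conditions: Bu3SnH, AIBN (cat.), toluene, 85 °C
Reagents that add atoms: none
Why: Radical chain dehalogenation gives the C18 methyl group; with the alkene now at C6=C7 the primary radical has no fast 3-exo or vinyl-shift pathway.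

Step 16
Reactants: 22 (4S,5R,10R)-11,14-dimethoxyabieta-6,8,11,13-tetraen-19,20-olide
Product: 23 (4S,5R,10R)-11,14-dioxoabieta-6,8,12-trien-19,20-olide
Conditions: (NH4)2Ce(NO3)6 (2.5 equiv), MeCN/H2O, 0 °C
Reagents that add atoms: water O
Why: Oxidative demethylation of a p-dimethoxyarene to the p-quinone: single-electron oxidation by tetravalent cerium, then attack of water at the two methoxy-bearing carbons.

Step 17
Reactants: 23 (4S,5R,10R)-11,14-dioxoabieta-6,8,12-trien-19,20-olide
Product: 24 12,13-epoxide of 23 (mixture of epoxide faces)
Conditions: 30% H2O2, Na2CO3, THF/H2O, 0 °C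
Reagents that add atoms: hydrogen peroxide OO
Why: Weitz–Scheffer epoxidation: hydroperoxide adds to the unsubstituted C12, the only unhindered β-position of the enedione, and closes the oxirane across C12–C13. The two new stereocentres are removed in step 18, so their configuration does not matter.

Step 18
Reactants: 24 12,13-epoxide of 23
Product: 25 (4S,5R,10R)-12-hydroxy-11,14-dioxoabieta-6,8,12-trien-19,20-olide
Conditions: conc. H2SO4, AcOH, 0 °C → rt
Reagents that add atoms: none
Why: Acid-catalysed isomerisation of a 2,3-epoxy-1,4-dione to the 2-hydroxy-1,4-quinone (oxirane opening and enolisation at unchanged oxidation level), the classical conversion of alkylquinone oxides into hydroxyquinones.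

Step 19
Reactants: 25 (4S,5R,10R)-12-hydroxy-11,14-dioxoabieta-6,8,12-trien-19,20-olide
Product: 26 (4S,5R,10R)-12-acetoxy-11,14-dioxoabieta-6,8,12-trien-19,20-olide
Conditions: Ac2O, pyridine, DMAP (cat.), CH2Cl2, 0 °C → rt
Reagents that add atoms: acetic anhydride CC(=O)OC(C)=O
Why: O-Acylation of the acidic C12 hydroxyl of a hydroxyquinone (a vinylogous carboxylic acid); the lactone and the three stereocentres are untouched.

## Compound list

1 | di-tert-butyl malonate | CC(C)(C)OC(=O)CC(=O)OC(C)(C)C | starting material
2 | 1-bromo-3-chloropropane | ClCCCBr | starting material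
3 | di-tert-butyl 2-(3-chloropropyl)malonate | CC(C)(C)OC(=O)C(CCCCl)C(=O)OC(C)(C)C | intermediate
4 | dimethyl malonate | COC(=O)CC(=O)OC | starting material
5 | 1,1-di-tert-butyl 5,5-dimethyl pentane-1,1,5,5-tetracarboxylate | COC(=O)C(CCCC(C(=O)OC(C)(C)C)C(=O)OC(C)(C)C)C(=O)OC | intermediate
6 | 1,1-di-tert-butyl 3-methyl 2-oxocyclohexane-1,1,3-tricarboxylate (racemic at the CH, largely enolised) | COC(=O)C1CCCC(C(=O)OC(C)(C)C)(C(=O)OC(C)(C)C)C1=O | intermediate
7 | 1,1-di-tert-butyl 3-methyl 2-(trifluoromethanesulfonyloxy)cyclohex-2-ene-1,1,3-tricarboxylate | COC(=O)C1=C(OS(=O)(=O)C(F)(F)F)C(C(=O)OC(C)(C)C)(C(=O)OC(C)(C)C)CCC1 | intermediate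
8 | tributyl(vinyl)stannane | C=C[Sn](CCCC)(CCCC)CCCC | starting material
9 | 1,1-di-tert-butyl 3-methyl 2-vinylcyclohex-2-ene-1,1,3-tricarboxylate | C=CC1=C(C(=O)OC)CCCC1(C(=O)OC(C)(C)C)C(=O)OC(C)(C)C | intermediate
10 | di-tert-butyl 3-(hydroxymethyl)-2-vinylcyclohex-2-ene-1,1-dicarboxylate | C=CC1=C(CO)CCCC1(C(=O)OC(C)(C)C)C(=O)OC(C)(C)C | intermediate
11 | di-tert-butyl 3-[(tert-butyldimethylsilyloxy)methyl]-2-vinylcyclohex-2-ene-1,1-dicarboxylate (ring A diene) | C=CC1=C(CO[Si](C)(C)C(C)(C)C)CCCC1(C(=O)OC(C)(C)C)C(=O)OC(C)(C)C | intermediate
12 | 2-isopropylphenol | CC(C)c1ccccc1O | starting material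
13 | 2-isopropyl-1,4-benzoquinone | CC(C)C1=CC(=O)C=CC1=O | intermediate
14 | endo cycloadduct, (8R,9R,10S): cis-fused 11,14-enedione, C5=C6 and C12=C13, 4,4-bis(tert-butoxycarbonyl), 10-CH2OTBS, H8/H9/C20 cis | CC(C)C1=CC(=O)[C@@H]2[C@H](C1=O)CC=C3C(C(=O)OC(C)(C)C)(C(=O)OC(C)(C)C)CCC[C@]23CO[Si](C)(C)C(C)(C)C | intermediate
15 | (10R)-11,14-hydroquinone corresponding to 14 (ring C aromatic, C5=C6) | CC(C)c1cc(O)c2c(c1O)CC=C3C(C(=O)OC(C)(C)C)(C(=O)OC(C)(C)C)CCC[C@]23CO[Si](C)(C)C(C)(C)C | intermediate (not isolated)
16 | (10R)-11,14-dimethyl ether of 15 | CC(C)c1cc(OC)c2c(c1OC)CC=C3C(C(=O)OC(C)(C)C)(C(=O)OC(C)(C)C)CCC[C@]23CO[Si](C)(C)C(C)(C)C | intermediate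
17 | (10R)-hydroxy diacid: 20-hydroxy-11,14-dimethoxy, C4 dicarboxylic acid, C5=C6 | CC(C)c1cc(OC)c2c(c1OC)CC=C3C(C(=O)O)(C(=O)O)CCC[C@]23CO | intermediate (not isolated)
18 | (4S,10R)-11,14-dimethoxy-19,20-olide 18-oic acid, C5=C6 (lactone carbonyl cis to C20) | c1c(C(C)C)c(OC)c2c(c1OC)[C@]13CCC[C@](C(=O)O)(C(=O)OC1)C3=CC2 | intermediate
19 | (4S,10R)-18-hydroxy-11,14-dimethoxy-19,20-olide, C5=C6 | c1c(C(C)C)c(OC)c2c(c1OC)[C@]13CCC[C@](CO)(C(=O)OC1)C3=CC2 | intermediate
20 | (4S,5R,10R)-18-hydroxy-11,14-dimethoxyabieta-6,8,11,13-tetraen-19,20-olide (H5 trans to C20) | c1c(C(C)C)c(OC)c2c(c1OC)[C@]13CCC[C@](CO)(C(=O)OC1)[C@@H]3C=C2 | intermediate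
21 | (4R,5R,10R)-18-iodo-11,14-dimethoxyabieta-6,8,11,13-tetraen-19,20-olide | c1c(C(C)C)c(OC)c2c(c1OC)[C@]13CCC[C@](CI)(C(=O)OC1)[C@@H]3C=C2 | intermediate
22 | (4S,5R,10R)-11,14-dimethoxyabieta-6,8,11,13-tetraen-19,20-olide | c1c(C(C)C)c(OC)c2c(c1OC)[C@]13CCC[C@](C)(C(=O)OC1)[C@@H]3C=C2 | intermediate
23 | (4S,5R,10R)-11,14-dioxoabieta-6,8,12-trien-19,20-olide | C1=C(C(C)C)C(=O)C2=C(C1=O)[C@]13CCC[C@](C)(C(=O)OC1)[C@@H]3C=C2 | intermediate
24 | 12,13-epoxide of 23 (both epoxide faces; 4S,5R,10R unchanged) | C15OC5(C(C)C)C(=O)C2=C(C1=O)[C@]34CCC[C@](C)(C(=O)OC3)[C@@H]4C=C2 | intermediate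
25 | (4S,5R,10R)-12-hydroxy-11,14-dioxoabieta-6,8,12-trien-19,20-olide | OC1=C(C(C)C)C(=O)C2=C(C1=O)[C@]13CCC[C@](C)(C(=O)OC1)[C@@H]3C=C2 | intermediate
26 | (4S,5R,10R)-12-acetoxy-11,14-dioxoabieta-6,8,12-trien-19,20-olide | CC(=O)OC1=C(C(C)C)C(=O)C2=C(C1=O)[C@]13CCC[C@](C)(C(=O)OC1)[C@@H]3C=C2 | target

## Step count and least certain steps

Total: 19 steps. Longest linear sequence: 18 steps (1–7, then 9–19); step 8 is a one-step side branch.

**Step 9 (key step).**
- Most likely to go wrong: slow cycloaddition, because the diene has a fully substituted terminus with an inside CH2OSi group and an inductively deactivating gem-diester. Over long reaction times the allylic silyl ether may ionise or the tert-butyl esters cleave under the strong acid, and facial selectivity may erode if an uncatalysed or achiral-acid pathway takes over.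
- Fallback (from 11 and 13, back at 18): enantiocontrol is moved to a classical resolution. The cycloaddition is promoted by an achiral Lewis acid (MeAlCl2, CH2Cl2, −78 → −20 °C) to give the racemic endo adduct F1. Steps 10 and 11 are applied unchanged and lead through the racemic hydroquinone F2 (not isolated), the racemic dimethyl ether F3 and the racemic hydroxy diacid F4 (not isolated) to the racemic lactone acid F5. Crystallisation with 1-phenylethylamine should give the salt F6 of the required enantiomer (the handedness of the amine is selected so that this salt is the less soluble one). Acidification returns 18.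

**Step 13.**
- Most likely to go wrong: incomplete equilibration. The conjugated isomer gains conjugation but loses one alkene substituent, so the margin may be small. Kinetic protonation of the delocalised anion should occur from the more open lactone face and give the cis junction, which is corrected only if C5 equilibrates fully.
- Fallback (from 19, back at 23): the isomerisation is postponed to the quinone stage, where vinylogous enolisation gives a much larger driving force. Iodination of 19 as in step 14 gives the C5=C6 iodide F7. Hydrogenolysis (H2, Pd/C, Et3N, EtOAc) avoids a homoallyl radical and gives the C18-methyl arene F8. Oxidation with (NH4)2Ce(NO3)6 gives the C5=C6 quinone F9. In F9 the C7 hydrogens are γ to the C11 carbonyl, and a trace of Et3N in CH2Cl2 should move the double bond to C6=C7 through the extended dienol, under thermodynamic control at C5, to give 23.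

**Step 3.**
- Most likely to go wrong: reversal of the Claisen step by methoxide at the ketone next to quaternary C4, or stalling, because the starting malonate anion is almost as stable as the product enolate.
- Fallback (from 1, back at 6): ring A is closed by alkylation instead of acylation. C-Acylation of the magnesium enolate of 1 (MgCl2, Et3N, MeCN) with methyl 3-chloro-3-oxopropanoate gives the acylmalonate F10. Double C-alkylation with 1,3-dibromopropane (Cs2CO3, DMF) forms C3–C4 and C1–C10 and gives 6.

**Step 12.**
- Most likely to go wrong: hydroboration of C5=C6 assisted by the neighbouring acyloxyborane, or slow reduction of the very hindered acid that allows attack on the lactone.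
- Fallback (from 18, back at 19): the acid is converted with (COCl)2 and catalytic DMF into the acid chloride F11, which NaBH4 in THF at −20 °C reduces to 19 without a borane.

**Step 16.**
- Most likely to go wrong: oxidation at the conjugated C6=C7 bond, because the arene radical cation is delocalised onto it and water or nitrate can add at C6 or C7.
- Fallback (from 22, back at 23): non-oxidative demethylation with BBr3 (CH2Cl2, −78 → 0 °C) gives the hydroquinone F12, which Ag2O in Et2O dehydrogenates to 23.

**Step 18.**
- Most likely to go wrong: opening of the oxirane in the wrong sense with acyl migration and ring contraction, or acid-induced degradation of the dienone.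
- Fallback (from 23, back at 25): oxidative amination with morpholine (EtOH, air) at the free C12 position gives the aminoquinone F13. Hydrolysis of this vinylogous amide (dilute H2SO4, dioxane, 60 °C) gives 25.

## Further compounds

F1 | step 9 | racemic endo adduct (14 with its mirror image) | CC(C)C1=CC(=O)[C@@H]2[C@H](C1=O)CC=C3C(C(=O)OC(C)(C)C)(C(=O)OC(C)(C)C)CCC[C@]23CO[Si](C)(C)C(C)(C)C.CC(C)C1=CC(=O)[C@H]2[C@@H](C1=O)CC=C3C(C(=O)OC(C)(C)C)(C(=O)OC(C)(C)C)CCC[C@@]23CO[Si](C)(C)C(C)(C)C
F2 | step 9 | racemic hydroquinone (15 with its mirror image; not isolated) | CC(C)c1cc(O)c2c(c1O)CC=C3C(C(=O)OC(C)(C)C)(C(=O)OC(C)(C)C)CCC[C@]23CO[Si](C)(C)C(C)(C)C.CC(C)c1cc(O)c2c(c1O)CC=C3C(C(=O)OC(C)(C)C)(C(=O)OC(C)(C)C)CCC[C@@]23CO[Si](C)(C)C(C)(C)C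
F3 | step 9 | racemic dimethyl ether (16 with its mirror image) | CC(C)c1cc(OC)c2c(c1OC)CC=C3C(C(=O)OC(C)(C)C)(C(=O)OC(C)(C)C)CCC[C@]23CO[Si](C)(C)C(C)(C)C.CC(C)c1cc(OC)c2c(c1OC)CC=C3C(C(=O)OC(C)(C)C)(C(=O)OC(C)(C)C)CCC[C@@]23CO[Si](C)(C)C(C)(C)C
F4 | step 9 | racemic hydroxy diacid (17 with its mirror image; not isolated) | CC(C)c1cc(OC)c2c(c1OC)CC=C3C(C(=O)O)(C(=O)O)CCC[C@]23CO.CC(C)c1cc(OC)c2c(c1OC)CC=C3C(C(=O)O)(C(=O)O)CCC[C@@]23CO
F5 | step 9 | racemic lactone acid (18 with its mirror image) | c1c(C(C)C)c(OC)c2c(c1OC)[C@]13CCC[C@](C(=O)O)(C(=O)OC1)C3=CC2.c1c(C(C)C)c(OC)c2c(c1OC)[C@@]13CCC[C@@](C(=O)O)(C(=O)OC1)C3=CC2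
F6 | step 9 | 1-phenylethylammonium salt of 18 (one enantiomer of the amine, its stereocentre left unspecified in the SMILES) | c1c(C(C)C)c(OC)c2c(c1OC)[C@]13CCC[C@](C(=O)[O-])(C(=O)OC1)C3=CC2.CC([NH3+])c1ccccc1
F7 | step 13 | (10R)-18-iodo-11,14-dimethoxy-19,20-olide with C5=C6 | c1c(C(C)C)c(OC)c2c(c1OC)[C@]13CCC[C@](CI)(C(=O)OC1)C3=CC2
F8 | step 13 | (4S,10R)-11,14-dimethoxy-19,20-olide with C5=C6 and C18 methyl | c1c(C(C)C)c(OC)c2c(c1OC)[C@]13CCC[C@](C)(C(=O)OC1)C3=CC2
F9 | step 13 | (4S,10R)-11,14-dioxoabieta-5,8,12-trien-19,20-olide | C1=C(C(C)C)C(=O)C2=C(C1=O)[C@]13CCC[C@](C)(C(=O)OC1)C3=CC2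
F10 | step 3 | 1,1-di-tert-butyl 3-methyl 2-oxopropane-1,1,3-tricarboxylate | COC(=O)CC(=O)C(C(=O)OC(C)(C)C)C(=O)OC(C)(C)C
F11 | step 12 | acid chloride of 18 | c1c(C(C)C)c(OC)c2c(c1OC)[C@]13CCC[C@](C(Cl)=O)(C(=O)OC1)C3=CC2
F12 | step 16 | (4S,5R,10R)-11,14-dihydroxyabieta-6,8,11,13-tetraen-19,20-olide | c1c(C(C)C)c(O)c2c(c1O)[C@]13CCC[C@](C)(C(=O)OC1)[C@@H]3C=C2
F13 | step 18 | (4S,5R,10R)-12-morpholino-11,14-dioxoabieta-6,8,12-trien-19,20-olide | N1(CCOCC1)C4=C(C(C)C)C(=O)C2=C(C4=O)[C@]35CCC[C@](C)(C(=O)OC3)[C@@H]5C=C2
A1 | alternative 1 | tetracyclic C11 arylboronate with C13 isopropyl and C6=C7 | CC(C)c1cc2c(c(c1)B1OC(C)(C)C(C)(C)O1)[C@]13CCC[C@](C)(C(=O)OC1)[C@@H]3C=C2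
A2 | alternative 1 | lactone diyne: C10 alkynyl pinacol boronate and C5 (Z)-but-1-en-3-ynyl arm | CC1(C)OB(C#C[C@]23CCC[C@](C)(C(=O)OC2)[C@@H]3/C=C\C#C)OC1(C)C
A3 | alternative 1 | 3-methylbut-1-yne | CC(C)C#C
A4 | alternative 2 | bridged cyclopentanone linking C4 and C10 through C19 and C20 | COc1c(C(C)C)c(OC)c2c(c1OC)[C@]13CCC[C@](C)(C(=O)C1)[C@@H]3CC2
A5 | alternative 2 | 20-nor C19 diazomethyl ketone with 10β-H | COc1c(C(C)C)c(OC)c2c(c1OC)[C@H]3CCC[C@](C)(C(=O)C=[N+]=[N-])[C@@H]3CC2
A6 | alternative 3 | trans-fused tricycle with C1=C2, C19 methyl ester and C20 silyl ether | COc1c(C(C)C)c(OC)c2c(c1OC)[C@@]1(CO[Si](C)(C)C(C)(C)C)C=CC[C@](C)(C(=O)OC)[C@@H]1CC2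
A7 | alternative 3 | benzo-tethered triene: aryl 1,3-diene with CH2OTBS on C10 and (Z)-2-methyl enoate | COc1c(C(C)C)c(OC)c(CC/C=C(/C)C(=O)OC)c(c1OC)/C(CO[Si](C)(C)C(C)(C)C)=C/C=C
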